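The numbers in the tables were computed on assumed constants, and the scatter is random.

Each hand of the substrate is a small charge beside the partner, one part against 4.00, so I follow rates as fractions of each hand's own charge.

| flask | left-handed substrate | right-handed substrate | partner | temperature | remark | time |
|---|---|---|---|---|---|---|
| ash | 0.050 M | 0.050 M | 2 equiv | 58 °C | run made earlier |  |
| oak | 0.050 M | 0.050 M | 8 equiv | 74 °C | run made earlier |  |
| alder | 0.075 M | 0.075 M | 4 equiv | 58 °C | run made earlier |  |
| noon | 0.050 M | 0.050 M | 4.00 equiv | 65 °C |  | 30 h |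
| dawn | 0.050 M | 0.050 M | 4.00 equiv | 50 °C |  | 30 h |
| autumn | 0.050 M | 0.050 M | 4.00 equiv | 80 °C |  | 30 h |

| run | time / h | left-handed product / % | right-handed product / % | left-handed substrate / % |
|---|---|---|---|---|
| ash | 1.33 | 2 | 0 | 49 |
| ash | 2.00 | 0 | 1 | 46 |
| ash | 3.00 | 0 | 1 | 51 |
| ash | 5.00 | 2 | 0 | 49 |
| ash | 8.00 | 0 | 0 | 53 |
| ash | 12.0 | 3 | 2 | 51 |
| ash | 20.0 | 7 | 0 | 45 |
| oak | 1.50 | 2 | 2 | 47 |
| oak | 3.00 | 4 | 6 | 44 |
| oak | 5.00 | 8 | 2 | 38 |
| oak | 6.00 | 9 | 3 | 40 |
| oak | 8.00 | 11 | 6 | 42 |
| oak | 10.0 | 16 | 2 | 38 |
| oak | 12.0 | 19 | 7 | 35 |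
| alder | 1.50 | 0 | 0 | 54 |
| alder | 5.00 | 1 | 1 | 49 |
| alder | 8.00 | 6 | 3 | 47 |
| alder | 12.0 | 5 | 4 | 43 |
| alder | 20.0 | 9 | 0 | 42 |

(readings scatter by 2 percentage points)

- partner is single-handed; left-handed substrate and right-handed substrate are mirror images of each other, charged as a racemate, each of them at the stated concentration
- the handed part of partner does not stay in what it makes, so the products of the two hands are mirror images too

- the best flask by share of left-handed product in all that became left-handed product or right-handed product; "all alike" if 1.5 percentage points covers them all (noon / dawn / autumn / all alike)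
- share of left-handed product in all that became left-handed product or right-handed product, noon
- share of left-handed product in all that became left-handed product or right-handed product, dawn
- share of left-handed product in all that became left-handed product or right-handed product, autumn

Pooled over oak, left-handed product to right-handed product reads 2.46, and pooled over ash and alder it reads 2.92. I take these noisy readings as the selectivity factor, the ratio of the two rates at the start.

The last readings give the left hand 0.0317 h⁻¹ in oak and 0.00900 h⁻¹ in alder. Per unit of partner, that is a rise of 2.64 from 58 °C to 74 °C. I assume the rate follows the partner, so autumn starts from oak with half the partner and a temperature factor of 1.44, at 0.0228 h⁻¹.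

Unslowed, that is 0.683 of exponent for autumn in 30 h. By my reckoning this leaves autumn's left hand at 0.505, its right hand at 0.758 and its partner at 0.816. I put the mean partner factor, 0.908, back in and go round once more. In my reckoning autumn's hands now end at 0.538 and 0.777.

Their quotient, the fraction of the left hand left over the fraction of the right hand left, is the hand ratio 0.692, the factor on the selectivity factor at that moment. My autumn share is 67.5%. Dawn, at 0.00369 h⁻¹, keeps a hand ratio of 0.930 in my reckoning, so for dawn I stay near 74.5%, the share that the pooled ratio of ash and alder gives, and this is lower than the forecast's dawn.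

The forecast gives 74% for noon, 80% for dawn and 68% for autumn, and says: “Dawn should therefore be best, though the data are noisy and the ranges overlap”.

The flasks give 84.7% for noon, 90.6% for dawn and 73.9% for autumn, and the best is dawn.

    left-handed product ⇌ right-handed product (k = 2.10 × 10⁻⁶ s⁻¹, Ea = 124 kJ mol⁻¹)
    partner ⇌ dormant form (K = 0.100, k = 9.90 × 10⁻⁵ s⁻¹, Ea = 111 kJ mol⁻¹, ΔH = −19.0 kJ mol⁻¹)
    partner + right-handed substrate → right-handed product (k = 1.00 × 10⁻⁵ M⁻¹ s⁻¹, Ea = 102 kJ mol⁻¹)
    partner + left-handed substrate → left-handed product (k = 4.60 × 10⁻⁵ M⁻¹ s⁻¹, Ea = 77.0 kJ mol⁻¹)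
    left-handed substrate ⇌ right-handed substrate (k = 2.20 × 10⁻⁵ s⁻¹, Ea = 113 kJ mol⁻¹)
    (constants at 80 °C)

In autumn at 30.0 h, the forward use of left-handed substrate by partner runs at 0.31 of its forward passing into right-handed substrate, slower than that passing, and the hand ratio stands at 0.884, higher than my 0.692. The neighbour of autumn charged with 16.0 equiv of partner reaches a hand ratio of 0.599 at 30.0 h, lower than that of autumn, with a share of 69.3%.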